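The constants are made up; the rest is arithmetic.

At the [J] of the charge, free X is bound by J at 33.2 h⁻¹, far faster than bound catalyst releases E, at 0.551 h⁻¹. That release rate is 2.0 h⁻¹ times the 27.5 % of bound catalyst standing as Q. Q falling to X and E is slower than J.X turning into Q at 30 h⁻¹, which makes it the rate-limiting step, with J.X and Q as the resting state while [J] stands high. Meanwhile pairs of J leave as J2.

the same everywhere: X 52 mM
- delta: J 0.40 M; time 3.0 h; everything together in a closed stirred flask, run for 3.0 h
- eta: J 0.40 M; a single well-mixed tank run continuously and read at steady state, 3.0 h in it on average
- alpha: J 0.40 M (fed, over 3.00 h); time 3.0 h; all but J at the start; J goes in evenly over 3.00 h, the run ends at 3.0 h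

1. the set-up with the highest amount of E at the outlet or at the end, in percent of the J put in ("none" if the first two lie within 2 percentage points) (delta / eta / alpha / none)
2. amount of E at the outlet or at the end, in percent of the J put in, delta
3. amount of E at the outlet or at the end, in percent of the J put in, eta
4. amount of E at the outlet or at the end, in percent of the J put in, alpha

- a species is counted by the J in it: one J2 counts as two
- amounts and yields of E count X.E too
- a doubled species enters its step squared and goes two at a time
- the stated concentrations are those of everything mixed, before any reaction; amounts are the same in each set-up
- the feed brings no volume worth counting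
- run time (delta): 3.0 h

The release rate times [X] times the run time, over the [J] of the charge, gives 21.5 %: the capacity number, the share of the J put in that fully loaded catalyst can turn into E during the run. Is this one number enough? It assumes full loading from the first minute, so each vessel needs a test.

In delta, step 4 by itself takes [J] down a second-order curve to 0.0571 M. Integrating the bound share of the catalyst along that curve in closed form gives a mean loading of 0.938, hence 20.2 %. In eta, feed and step 4 balance near 0.133 M, so the loading is 0.953 and the tank gives 20.5 %. In alpha, the feed needs 0.390 h to bring in as much J as there is X; charging the run with that delay gives 18.7 %. Eta and delta then lie 0.3 percentage points apart, inside the margin, so this reckoning names no winner.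

The forecast gives 19.2 %, 19.4 % and 18.2 % for delta, eta and alpha, and none as best, holding that the small differences “keep all three within about a point”.

    Q → X + E (k1 = 2.0 h⁻¹)
    J + X → J.X (k2 = 83 M⁻¹ h⁻¹)
    X + E ⇌ X.E, settled at all times (K3 = 1.2 M⁻¹)
    2 J → J2 (k4 = 2.5 M⁻¹ h⁻¹)
    J.X ⇌ Q (K5 = 0.38, k5 = 30 h⁻¹)

The simulation gives 19.1 % for delta, 19.0 % for eta and 16.5 % for alpha, so the best is none, and alpha stands 2.2 points below the delayed capacity. Delta reaches 0.888 of its capacity number, and at 3.00 h its free X is 15.8 % of the catalyst charged. Scaled to the 0.013 M of X in the neighbour of delta, the capacity number becomes 5.37 %. That flask holds 4.88 % of E at 3.00 h.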